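**Plan**

- Retrosynthesis: the two O–CH3 bonds masking the ring B hydroxyls are cut first, then the four C–Br bonds ortho to the outer phenol OH groups. The C–OH bonds of rings A and C are then traced back to C–acetyl bonds, and the two diaryl ether C–O bonds are cut last, leading to bromanil and 3'-bromo-4'-hydroxyacetophenone.
- Forward: no ring is formed. Ring B comes from bromanil and rings A and C from the acetophenone. The sequence is double addition–elimination on the quinone, reductive methylation, double Baeyer–Villiger oxygen insertion, acetate methanolysis, ortho,ortho-dibromination of each outer phenol, and demethylation.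
- Enabling feature: in rings A and C the hydroxyl-bearing carbon lies para to the ether oxygen, exactly where the acetyl carbon of a 4-acetylphenoxy ring sits. Ring B is hexasubstituted (two aryloxy O, two O, two Br) and has no C–H for peracid or bromine to attack.
- The bromine ortho to each ether oxygen (meta to OH) could not be placed cleanly by a late bromination, so it is carried in with the acetophenone. The other four outer bromines enter ortho to the freed hydroxyls.
- Stereochemistry: the target has no stereocentre and no stereogenic double bond, so nothing needs to be controlled.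

Key step: step 3

Remark: ring B is the central ring and rings A and C are the two identical outer rings; both arms are treated identically throughout.

**Route**

Step 1
Reactants: 1 bromanil (tetrabromo-1,4-benzoquinone); 2 1-(3-bromo-4-hydroxyphenyl)ethan-1-one (2 equiv)
Product: 3 2,5-bis(4-acetyl-2-bromophenoxy)-3,6-dibromocyclohexa-2,5-diene-1,4-dione
Conditions: K2CO3, MeCN, 0 °C to rt, N2
Reagents that add atoms: none
Why: Twofold addition–elimination (vinylogous acyl substitution) of the phenoxide on the tetrahaloquinone should stop at the 2,5-pattern, because the first aryloxy group deactivates the carbonyl it is conjugated with and so sends the second phenoxide to the carbon para to it, while the electron-poor phenoxide of 2 is a poor one-electron donor towards bromanil and too weak a nucleophile to displace a third bromide at two equivalents.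

Step 2
Reactants: 3 2,5-bis(4-acetyl-2-bromophenoxy)-3,6-dibromocyclohexa-2,5-diene-1,4-dione
Product: 5 1,4-bis(4-acetyl-2-bromophenoxy)-2,5-dibromo-3,6-dimethoxybenzene, via hydroquinone 4 (not isolated)
Conditions: Na2S2O4, Bu4NBr (cat.), THF/H2O, rt; then aq KOH, Me2SO4, 0 °C to rt, Ar
Reagents that add atoms: dimethyl sulfate, COS(=O)(=O)OC
Why: Reductive methylation of a quinone, in which dithionite reduces the quinone to the hydroquinone and a phase-transfer Williamson O-methylation follows in the same flask, should cap both ring B oxygens, with excess dithionite keeping the dianion reduced and the low temperature letting alkylation outrun any aryl transfer between neighbouring oxygens.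

Step 3
Reactants: 5 1,4-bis(4-acetyl-2-bromophenoxy)-2,5-dibromo-3,6-dimethoxybenzene
Product: 6 [(2,5-dibromo-3,6-dimethoxy-1,4-phenylene)bis(oxy)]bis(3-bromo-4,1-phenylene) diacetate
Conditions: mCPBA (excess), CF3CO2H, CH2Cl2, 0 °C to rt
Reagents that add atoms: 3-chloroperoxybenzoic acid (mCPBA), OOC(=O)c1cccc(Cl)c1
Why: Protonation of each acetyl carbonyl by CF3CO2H lets the peracid add to give the tetrahedral Criegee adduct, within which the 3-bromo-4-aryloxyphenyl group shifts from carbon to the proximal peroxide oxygen as 3-chlorobenzoate departs, so that the acetyl-bearing carbon of rings A and C trades its C–C(=O) bond for the C–O bond of an acetate. The closest known reaction type is the Baeyer–Villiger oxidation of 4-aryloxy- and 3-bromo-4-alkoxyacetophenones to aryl acetates. No ring is closed and no stereocentre is created. The step needs aryl rather than methyl migration, which is secured by the ether oxygen para to the migrating carbon, whose lone pair stabilises the positive charge building up in the migrating aryl, the meta bromine slowing but not redirecting the shift. It also needs the peracid to leave ring B alone, which the substrate ensures because ring B has no C–H to hydroxylate and carries two bromines, while methyl ethers, aryl bromides and diaryl ethers are inert to mCPBA/CF3CO2H at room temperature.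

Step 4
Reactants: 6 [(2,5-dibromo-3,6-dimethoxy-1,4-phenylene)bis(oxy)]bis(3-bromo-4,1-phenylene) diacetate
Product: 7 4,4'-[(2,5-dibromo-3,6-dimethoxy-1,4-phenylene)bis(oxy)]bis(3-bromophenol)
Conditions: K2CO3 (cat.), MeOH/THF, rt
Reagents that add atoms: none
Why: Base-catalysed transesterification (Zemplén-type methanolysis) of the two aryl acetates should free both outer phenols under conditions that leave methyl ethers, diaryl ethers and aryl bromides untouched.

Step 5
Reactants: 7 4,4'-[(2,5-dibromo-3,6-dimethoxy-1,4-phenylene)bis(oxy)]bis(3-bromophenol)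
Product: 8 4,4'-[(2,5-dibromo-3,6-dimethoxy-1,4-phenylene)bis(oxy)]bis(2,3,6-tribromophenol)
Conditions: Br2 (4.2 equiv), AcOH/CH2Cl2, 0 °C to rt
Reagents that add atoms: bromine, BrBr
Why: Electrophilic aromatic bromination directed by each free phenol OH should fill its two ortho positions and stop there, since the para position is blocked by the ether oxygen, the one remaining C–H of each outer ring is meta to OH on a ring that by then bears three bromines, and ring B has no C–H.

Step 6
Reactants: 8 4,4'-[(2,5-dibromo-3,6-dimethoxy-1,4-phenylene)bis(oxy)]bis(2,3,6-tribromophenol)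
Product: 9 2,5-dibromo-3,6-bis(2,3,5-tribromo-4-hydroxyphenoxy)benzene-1,4-diol (CNP0163357.0)
Conditions: BBr3 (excess), CH2Cl2, −78 °C to rt; H2O quench
Reagents that add atoms: none
Why: Lewis-acid cleavage of aryl methyl ethers by BBr3, through boron–oxygen complexation and bromide attack at the methyl carbon, should unmask the two ring B hydroxyls, while the diaryl ether C–O bonds offer no sp3 carbon for bromide and are retained.

**Compound list**

1 | bromanil (2,3,5,6-tetrabromocyclohexa-2,5-diene-1,4-dione) | O=C1C(Br)=C(Br)C(=O)C(Br)=C1Br | starting material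
2 | 1-(3-bromo-4-hydroxyphenyl)ethan-1-one (3'-bromo-4'-hydroxyacetophenone) | CC(=O)c1ccc(O)c(Br)c1 | starting material
3 | 2,5-bis(4-acetyl-2-bromophenoxy)-3,6-dibromocyclohexa-2,5-diene-1,4-dione | O=C1C(Br)=C(Oc2ccc(C(C)=O)cc2Br)C(=O)C(Br)=C1Oc1ccc(C(C)=O)cc1Br | intermediate
4 | 2,5-bis(4-acetyl-2-bromophenoxy)-3,6-dibromobenzene-1,4-diol (hydroquinone, not isolated) | Oc1c(Br)c(Oc2ccc(C(C)=O)cc2Br)c(O)c(Br)c1Oc1ccc(C(C)=O)cc1Br | intermediate
5 | 1,4-bis(4-acetyl-2-bromophenoxy)-2,5-dibromo-3,6-dimethoxybenzene | COc1c(Br)c(Oc2ccc(C(C)=O)cc2Br)c(OC)c(Br)c1Oc1ccc(C(C)=O)cc1Br | intermediate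
6 | [(2,5-dibromo-3,6-dimethoxy-1,4-phenylene)bis(oxy)]bis(3-bromo-4,1-phenylene) diacetate | COc1c(Br)c(Oc2ccc(OC(C)=O)cc2Br)c(OC)c(Br)c1Oc1ccc(OC(C)=O)cc1Br | intermediate
7 | 4,4'-[(2,5-dibromo-3,6-dimethoxy-1,4-phenylene)bis(oxy)]bis(3-bromophenol) | COc1c(Br)c(Oc2ccc(O)cc2Br)c(OC)c(Br)c1Oc1ccc(O)cc1Br | intermediate
8 | 4,4'-[(2,5-dibromo-3,6-dimethoxy-1,4-phenylene)bis(oxy)]bis(2,3,6-tribromophenol) | COc1c(Br)c(Oc2cc(Br)c(O)c(Br)c2Br)c(OC)c(Br)c1Oc1cc(Br)c(O)c(Br)c1Br | intermediate
9 | 2,5-dibromo-3,6-bis(2,3,5-tribromo-4-hydroxyphenoxy)benzene-1,4-diol | Oc1c(Br)cc(Oc2c(O)c(Br)c(Oc3cc(Br)c(O)c(Br)c3Br)c(O)c2Br)c(Br)c1Br | target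

**Step count and risks**

Total step count: 6. Longest linear sequence: 6 steps, from bromanil 1 to the target 9.

Steps most likely to fail:

Step 3 (key step). The aryl shift may be sluggish because the meta bromine and the electron-poor aryloxy substituent lower the migratory aptitude. Alternatively the peracid may attack the tetraoxygenated ring B with oxidative loss of methyl. The fallback replaces oxygen insertion by nitrogen insertion and sets out from 5. Condensation with NH2OH·HCl and NaOAc in refluxing EtOH should give the bis-(E)-oxime of 5, 1,4-bis{2-bromo-4-[(1E)-1-(hydroxyimino)ethyl]phenoxy}-2,5-dibromo-3,6-dimethoxybenzene F1. Beckmann rearrangement (2,4,6-trichloro-1,3,5-triazine, DMF, rt), in which the aryl group anti to the oxime OH migrates, should give 1,4-bis(4-acetamido-2-bromophenoxy)-2,5-dibromo-3,6-dimethoxybenzene F2. Acid hydrolysis (HCl, EtOH/H2O, reflux) should give 1,4-bis(4-amino-2-bromophenoxy)-2,5-dibromo-3,6-dimethoxybenzene F3. Diazotisation (NaNO2, H2SO4, 0 °C) to the bis(diazonium) bis(hydrogensulfate) F4, used without isolation, followed by hydroxydediazoniation with Cu2O and Cu(NO3)2 in water, should deliver the bisphenol 7, where the route is rejoined.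

Step 1. Electron transfer from the phenoxide to the strongly oxidising quinone, substitution beyond two bromides, or hydrolysis of C–Br by adventitious water may erode the bis-ether. The fallback reverses the polarity of ether formation and sets out from 1. NaOMe (2 equiv) in MeOH should give 2,5-dibromo-3,6-dimethoxy-1,4-benzoquinone F5, and Na2S2O4 in EtOAc/H2O should reduce it to 2,5-dibromo-3,6-dimethoxybenzene-1,4-diol F6. Twofold SNAr of the dianion of F6 on commercial 1-(3-bromo-4-fluorophenyl)ethan-1-one (Cs2CO3, DMSO, 110 °C, Ar) should give 5 directly, rejoining the route at 5 and bypassing step 2.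

Step 2. The hydroquinone dianion may be reoxidised, the doubly flanked phenoxides may be alkylated incompletely, or base may induce a Smiles-type transfer of an acetyl-activated aryl group from an ether oxygen to the neighbouring phenoxide. The fallback protects ring B under reducing, non-basic conditions and changes the endgame; it sets out from 3. Reductive acetylation (Zn dust, Ac2O, NaOAc, rt) should give 2,5-bis(4-acetyl-2-bromophenoxy)-3,6-dibromo-1,4-phenylene diacetate F7. The same Baeyer–Villiger oxidation (mCPBA, CF3CO2H, CH2Cl2) should give the tetraacetate 2,5-bis(4-acetoxy-2-bromophenoxy)-3,6-dibromo-1,4-phenylene diacetate F8. Methanolysis (K2CO3, degassed MeOH) should give 2,5-dibromo-3,6-bis(2-bromo-4-hydroxyphenoxy)benzene-1,4-diol F9. Treatment with Br2 (5 equiv) in AcOH should first oxidise ring B to the quinone 2,5-dibromo-3,6-bis(2,3,5-tribromo-4-hydroxyphenoxy)cyclohexa-2,5-diene-1,4-dione F10, which is not isolated and shields ring B while rings A and C are dibrominated ortho to OH. Aqueous Na2S2O4 work-up should then reduce the quinone and give the target 9 directly.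

Further compounds
F1 | step 3 | 1,4-bis{2-bromo-4-[(1E)-1-(hydroxyimino)ethyl]phenoxy}-2,5-dibromo-3,6-dimethoxybenzene | COc1c(Br)c(Oc2ccc(/C(C)=N/O)cc2Br)c(OC)c(Br)c1Oc1ccc(/C(C)=N/O)cc1Br
F2 | step 3 | 1,4-bis(4-acetamido-2-bromophenoxy)-2,5-dibromo-3,6-dimethoxybenzene | COc1c(Br)c(Oc2ccc(NC(C)=O)cc2Br)c(OC)c(Br)c1Oc1ccc(NC(C)=O)cc1Br
F3 | step 3 | 1,4-bis(4-amino-2-bromophenoxy)-2,5-dibromo-3,6-dimethoxybenzene | COc1c(Br)c(Oc2ccc(N)cc2Br)c(OC)c(Br)c1Oc1ccc(N)cc1Br
F4 | step 3 | 4,4'-[(2,5-dibromo-3,6-dimethoxy-1,4-phenylene)bis(oxy)]bis(3-bromobenzenediazonium) bis(hydrogensulfate) | COc1c(Br)c(Oc2ccc([N+]#N)cc2Br)c(OC)c(Br)c1Oc1ccc([N+]#N)cc1Br.OS(=O)(=O)[O-].OS(=O)(=O)[O-]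
F5 | step 1 | 2,5-dibromo-3,6-dimethoxycyclohexa-2,5-diene-1,4-dione | COC1=C(Br)C(=O)C(OC)=C(Br)C1=O
F6 | step 1 | 2,5-dibromo-3,6-dimethoxybenzene-1,4-diol | COc1c(Br)c(O)c(OC)c(Br)c1O
F7 | step 2 | 2,5-bis(4-acetyl-2-bromophenoxy)-3,6-dibromo-1,4-phenylene diacetate | CC(=O)Oc1c(Br)c(Oc2ccc(C(C)=O)cc2Br)c(OC(C)=O)c(Br)c1Oc1ccc(C(C)=O)cc1Br
F8 | step 2 | 2,5-bis(4-acetoxy-2-bromophenoxy)-3,6-dibromo-1,4-phenylene diacetate | CC(=O)Oc1c(Br)c(Oc2ccc(OC(C)=O)cc2Br)c(OC(C)=O)c(Br)c1Oc1ccc(OC(C)=O)cc1Br
F9 | step 2 | 2,5-dibromo-3,6-bis(2-bromo-4-hydroxyphenoxy)benzene-1,4-diol | Oc1ccc(Oc2c(O)c(Br)c(Oc3ccc(O)cc3Br)c(O)c2Br)c(Br)c1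
F10 | step 2 | 2,5-dibromo-3,6-bis(2,3,5-tribromo-4-hydroxyphenoxy)cyclohexa-2,5-diene-1,4-dione | O=C1C(Br)=C(Oc2cc(Br)c(O)c(Br)c2Br)C(=O)C(Br)=C1Oc1cc(Br)c(O)c(Br)c1Br
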